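The numbers in the tables stem from a simulated flask with constants of no real substance.

If I put ochre and teal on the next plate, I must decide two things: whether ochre's nucleophile is enough for 4.0 h, and whether teal's extra free base earns its place.

| setting | midnight | summer | ochre | teal |
|---|---|---|---|---|
| electrophile | 0.039 M | 0.039 M | 0.039 M | 0.039 M |
| nucleophile | 0.076 M | 0.025 M | 0.0507 M | 0.0507 M |
| free base | 0.0585 M | 0.0585 M | 0.0590 M | 0.120 M |
| remark | run made earlier | run made earlier |  |  |
| time |  |  | 4.0 h | 4.0 h |

| run | time / min | electrophile / % | target / % |
|---|---|---|---|
| midnight | 6.00 | 59.6 | 32.9 |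
| midnight | 12.0 | 41.5 | 46.5 |
| midnight | 25.0 | 23.9 | 48.8 |
| midnight | 40.0 | 13.5 | 47.3 |
| midnight | 80.0 | 5.3 | 41.3 |
| summer | 15.0 | 73.2 | 19.2 |
| summer | 30.0 | 62.6 | 21.1 |
| summer | 50.0 | 58.0 | 17.6 |
| summer | 60.0 | 55.1 | 16.5 |
| summer | 80.0 | 51.6 | 14.0 |

(standard deviation of a reading: 1 percentage point)

- part of the electrophile that has reacted at the end, ochre
- part of the electrophile that has reacted at the end, teal
- what raising the concentration of free base from its lowest to its highest value here does to the part of the electrophile that has reacted (changes below 5 percentage points count as none) (no change / it falls / it rises)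

- no earlier run changes the charge of free base; that part of a forecast is a guess

I treat the loss of electrophile as first order in electrophile, with a constant that drifts as the nucleophile changes. Integrated, this needs one number per time, so I write:

ln(electrophile charged / electrophile left) = reach × nucleophile charged

In the summer run this logarithm climbs at 0.00328 min⁻¹ between its last two readings, a slope the scatter leaves loose. I carry that slope on to the end:

reach = [ln(charged / left at 80.0 min) + slope × (4.0 h − 80.0 min)] / 0.025 M = 47.5 M⁻¹

So the reach is the logarithmic fall of the electrophile by a given time, per unit of nucleophile charged, and my figure is for 4.0 h. At 80.0 min the midnight run shows 38.7 M⁻¹, more than the 26.5 M⁻¹ of the summer run. Ochre holds more nucleophile than the summer run, so my figure for ochre leans low.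

reacted in ochre = 1 − exp(−reach × 0.0507 M) = 91.0 %

No earlier run changes the free base, so I give teal the same figure as a guess. I charge ochre as it stands and keep teal as the test of free base.

The forecast stands lower for ochre at 87 %, with 85 % for teal and no change: “I lean towards little change”.

Ochre gives 93.8 % and teal 94.7 %, a change of 0.89 percentage points, so the trend reads no change.

    electrophile + nucleophile → acid set free + target (k = 0.0230 M⁻¹ s⁻¹)
    nucleophile + acid set free ⇌ protonated nucleophile, settled at all times (K = 55000 M⁻¹)
    acid set free + free base ⇌ salt of the base (K = 5900 M⁻¹, k = 0.0290 M⁻¹ s⁻¹)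
    nucleophile + target → over-reaction product (k = 0.00650 M⁻¹ s⁻¹)
    electrophile + target → side product (k = 0.00870 M⁻¹ s⁻¹)

Read back from its result, ochre's reach is 55.0 M⁻¹, larger than my 47.5 M⁻¹. I now use my reach on a neighbour of teal, charged with 0.020 M of nucleophile, which is 0.513 equiv to the electrophile. Its free base and time stay as in teal.

reacted in the neighbour = 1 − exp(−reach × 0.020 M) = 61.3 %

That neighbour gives 61.4 % reacted, with 38.6 % of the electrophile left and 5.80 % as target at the end.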